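## Retrosynthetic overview

1. Target ⇐ acetonide cleavage ⇐ catechol made by ortho-hydroxylation at C6 of a 7-hydroxyphthalide (the C5 and C7 oxygens come with the building blocks, the C6 oxygen by late oxidation).
2. 7-Hydroxyphthalide ⇐ one-pot Diels–Alder / aromatisation / lactonisation of a 3-aryloxy Brassard-type diene with a 4-silyloxybut-2-ynoate: ring B and the lactone ring are built together on the ring A oxygen, with no aryl–O coupling.
3. Diene ⇐ γ-deprotonation and O-silylation of a β-aryloxy pentenoate ⇐ oxa-Michael addition of the ring A phenol to methyl pent-2-ynoate.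
4. Ring A phenol ⇐ methyl orsellinate by C3 formylation, reduction and acetonide formation (the dioxine ring masks 4-OH and CH2OH).
5. Ring order: ring A (bought) → dioxine protecting ring → ring B plus lactone ring in one operation → dioxine ring opened last.

Assumption: the target has no stereocentre and no stereogenic double bond, so it is achiral and no enantiocontrol is needed.

## Route

Step 1
Reactants: 1 methyl 2,4-dihydroxy-6-methylbenzoate (methyl orsellinate)
Product: 3 methyl 3-formyl-2,4-dihydroxy-6-methylbenzoate, via chloro ether 2 (not isolated)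
Conditions: Cl2CHOMe (1.5 equiv), TiCl4 (3 equiv), CH2Cl2, −10 → 0 °C; then 1 M aq. HCl, 0 °C
Reagents that add atoms: dichloromethyl methyl ether, COC(Cl)Cl; water, O
Why: Rieche formylation, in which titanium bound to the two flanking phenols steers the electrophile to C3 and aqueous hydrolysis of chloro ether 2 releases the aldehyde (minor 5-formyl isomer removed by crystallisation); no stereocentre remains.

Step 2
Reactants: 3 methyl 3-formyl-2,4-dihydroxy-6-methylbenzoate
Product: 4 methyl 2,4-dihydroxy-3-(hydroxymethyl)-6-methylbenzoate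
Conditions: NaBH4 (1 equiv), THF/MeOH (4:1), 0 °C, 20 min; pH 6 phosphate buffer
Reagents that add atoms: none
Why: Chemoselective borohydride reduction of the aryl aldehyde beside the hindered methyl ester; low temperature and a near-neutral quench avoid ortho-quinone methide formation and over-reduction to the methyl compound.

Step 3
Reactants: 4 methyl 2,4-dihydroxy-3-(hydroxymethyl)-6-methylbenzoate
Product: 5 methyl 5-hydroxy-2,2,7-trimethyl-4H-1,3-benzodioxine-6-carboxylate
Conditions: 2,2-dimethoxypropane, PPTS (cat.), acetone, rt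
Reagents that add atoms: 2,2-dimethoxypropane, COC(C)(C)OC
Why: Acid-catalysed acetonide formation (transketalisation) on the salicyl alcohol, where the free 4-OH closes the dioxine ring while the 2-OH stays hydrogen-bonded to the ester carbonyl and remains free for the ether bond.

Step 4
Reactants: 5 methyl 5-hydroxy-2,2,7-trimethyl-4H-1,3-benzodioxine-6-carboxylate; 6 methyl pent-2-ynoate
Product: 7 methyl 5-{[(2E)-1-methoxy-1-oxopent-2-en-3-yl]oxy}-2,2,7-trimethyl-4H-1,3-benzodioxine-6-carboxylate
Conditions: Cs2CO3 (0.3 equiv), DMF, 60 °C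
Reagents that add atoms: none
Why: Base-catalysed oxa-Michael addition of the phenoxide to the β-carbon of the ynoate gives the β-aryloxy enoate (E isomer expected as the major one; any Z or deconjugated isomer converges in step 5), so the future diaryl ether C–O bond is made at an sp carbon.

Step 5
Reactants: 7 methyl 5-{[(2E)-1-methoxy-1-oxopent-2-en-3-yl]oxy}-2,2,7-trimethyl-4H-1,3-benzodioxine-6-carboxylate
Product: 9 methyl 5-{[(2Z,4E)-5-methoxy-5-(trimethylsilyloxy)penta-2,4-dien-3-yl]oxy}-2,2,7-trimethyl-4H-1,3-benzodioxine-6-carboxylate (silyl ketene acetal diene; geometric isomers used together), via lithium dienolate 8 (not isolated)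
Conditions: Me3SiCl (1.5 equiv), then LiN(iPr)2 (1.15 equiv), THF, −78 °C → rt; pentane, filtration; used crude
Reagents that add atoms: chlorotrimethylsilane, C[Si](C)(C)Cl
Why: Kinetic γ-deprotonation of the vinylogous ester with O-silylation is the standard way to Brassard-type dienes; the di-ortho-substituted, twisted ring A ester resists both attack and lateral deprotonation at −78 °C under in-situ silyl trapping, and the double-bond geometry is erased later on aromatisation.

Step 6
Reactants: 9 silyl ketene acetal diene; 10 methyl 4-hydroxybut-2-ynoate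
Product: 14 methyl 5-[(7-hydroxy-4-methyl-1-oxo-1,3-dihydro-2-benzofuran-5-yl)oxy]-2,2,7-trimethyl-4H-1,3-benzodioxine-6-carboxylate, via silyl ether 11 (not isolated), via cycloadduct 12 (not isolated), via hydroxy ester 13 (not isolated)
Conditions: 10 (2.5 equiv), N,O-bis(trimethylsilyl)acetamide (2.6 equiv), toluene, rt, 30 min; add 9, 110 °C, 24 h; then K2CO3 (0.2 equiv), MeOH, 0 °C → rt
Reagents that add atoms: none
Why: Proposed new method: the electron-rich 1,1,3-trioxygenated diene 9 should undergo a thermal Diels–Alder reaction with ynoate 11, its methyl-bearing terminus bonding to the β-carbon that carries CH2OSiMe3 and its ketene acetal carbon to the α-carbon, after which methanolysis expels MeOSiMe3 from the ketal carbon to aromatise ring B (the two sp3 centres of 12 vanish) and frees the benzylic alcohol, which closes onto the neighbouring ester, so ring B and the lactone ring arise in one operation; the closest known reactions are Brassard-diene/alkynoate benzannulations to resorcylates and the spontaneous lactonisation of 2-(hydroxymethyl)benzoates to phthalides.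

Step 7
Reactants: 14 methyl 5-[(7-hydroxy-4-methyl-1-oxo-1,3-dihydro-2-benzofuran-5-yl)oxy]-2,2,7-trimethyl-4H-1,3-benzodioxine-6-carboxylate
Product: 16 methyl 5-[(6,7-dihydroxy-4-methyl-1-oxo-1,3-dihydro-2-benzofuran-5-yl)oxy]-2,2,7-trimethyl-4H-1,3-benzodioxine-6-carboxylate, via ortho-quinone 15 (not isolated)
Conditions: IBX (1.2 equiv), DMF, rt, dark; then aq. Na2S2O4, EtOAc, 0 °C
Reagents that add atoms: 2-iodoxybenzoic acid (IBX), O=C1OI(=O)(O)c2ccccc12
Why: IBX ortho-oxygenation of a phenol, in which the phenol binds to pentavalent iodine and oxygen is delivered to the only free ortho carbon (C6, also activated by the adjacent aryloxy group) to give the ortho-quinone, which dithionite reduces at once to the catechol; ring A carries no free phenol or alcohol and is untouched.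

Step 8
Reactants: 16 methyl 5-[(6,7-dihydroxy-4-methyl-1-oxo-1,3-dihydro-2-benzofuran-5-yl)oxy]-2,2,7-trimethyl-4H-1,3-benzodioxine-6-carboxylate
Product: 17 methyl 2-[(6,7-dihydroxy-4-methyl-1-oxo-1,3-dihydro-2-benzofuran-5-yl)oxy]-4-hydroxy-3-(hydroxymethyl)-6-methylbenzoate (Compound NP-007516)
Conditions: 1 M aq. HCl/THF (1:4), rt
Reagents that add atoms: none
Why: Acid hydrolysis of the phenol/benzyl mixed ketal (acetonide) frees the 4-OH and the CH2OH, while the hindered methyl ester, the phthalide and the diaryl ether are stable to cold dilute acid; the product is achiral.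

## Compound list

1 | methyl 2,4-dihydroxy-6-methylbenzoate (methyl orsellinate) | COC(=O)c1c(C)cc(O)cc1O | starting material
2 | methyl 3-[chloro(methoxy)methyl]-2,4-dihydroxy-6-methylbenzoate (racemic; titanium-bound in the flask; not isolated) | COC(=O)c1c(C)cc(O)c(C(Cl)OC)c1O | intermediate
3 | methyl 3-formyl-2,4-dihydroxy-6-methylbenzoate | COC(=O)c1c(C)cc(O)c(C=O)c1O | intermediate
4 | methyl 2,4-dihydroxy-3-(hydroxymethyl)-6-methylbenzoate | COC(=O)c1c(C)cc(O)c(CO)c1O | intermediate
5 | methyl 5-hydroxy-2,2,7-trimethyl-4H-1,3-benzodioxine-6-carboxylate | COC(=O)c1c(C)cc2OC(C)(C)OCc2c1O | intermediate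
6 | methyl pent-2-ynoate | CCC#CC(=O)OC | starting material
7 | methyl 5-{[(2E)-1-methoxy-1-oxopent-2-en-3-yl]oxy}-2,2,7-trimethyl-4H-1,3-benzodioxine-6-carboxylate | COC(=O)c1c(C)cc2OC(C)(C)OCc2c1O/C(CC)=C/C(=O)OC | intermediate
8 | lithium dienolate of 7 (lithium 1-methoxy-3-aryloxypenta-1,3-dien-1-olate; geometry not defined; not isolated) | [Li+].COC(=O)c1c(C)cc2OC(C)(C)OCc2c1OC(=CC)C=C([O-])OC | intermediate
9 | methyl 5-{[(2Z,4E)-5-methoxy-5-(trimethylsilyloxy)penta-2,4-dien-3-yl]oxy}-2,2,7-trimethyl-4H-1,3-benzodioxine-6-carboxylate (drawn isomer; used with its geometric isomers) | COC(=O)c1c(C)cc2OC(C)(C)OCc2c1O/C(=C\C)/C=C(\OC)O[Si](C)(C)C | intermediate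
10 | methyl 4-hydroxybut-2-ynoate | COC(=O)C#CCO | starting material
11 | methyl 4-(trimethylsilyloxy)but-2-ynoate (not isolated) | COC(=O)C#CCO[Si](C)(C)C | intermediate
12 | Diels–Alder adduct: methyl 6-methoxy-3-methyl-6-(trimethylsilyloxy)-2-[(trimethylsilyloxy)methyl]-4-aryloxycyclohexa-1,4-diene-1-carboxylate, aryloxy being the benzodioxinyloxy group of 5 (racemic mixture of diastereomers; not isolated) | COC(=O)C1=C(CO[Si](C)(C)C)C(C)C(Oc2c(C(=O)OC)c(C)cc3OC(C)(C)OCc23)=CC1(OC)O[Si](C)(C)C | intermediate
13 | methyl 5-[5-hydroxy-3-(hydroxymethyl)-4-(methoxycarbonyl)-2-methylphenoxy]-2,2,7-trimethyl-4H-1,3-benzodioxine-6-carboxylate (not isolated) | COC(=O)c1c(O)cc(Oc2c(C(=O)OC)c(C)cc3OC(C)(C)OCc23)c(C)c1CO | intermediate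
14 | methyl 5-[(7-hydroxy-4-methyl-1-oxo-1,3-dihydro-2-benzofuran-5-yl)oxy]-2,2,7-trimethyl-4H-1,3-benzodioxine-6-carboxylate | O=C1OCc2c(C)c(Oc3c(C(=O)OC)c(C)cc4OC(C)(C)OCc34)cc(O)c12 | intermediate
15 | methyl 5-[(4-methyl-1,6,7-trioxo-1,3,6,7-tetrahydro-2-benzofuran-5-yl)oxy]-2,2,7-trimethyl-4H-1,3-benzodioxine-6-carboxylate (ortho-quinone; not isolated) | O=C1OCC2=C1C(=O)C(=O)C(Oc3c(C(=O)OC)c(C)cc4OC(C)(C)OCc34)=C2C | intermediate
16 | methyl 5-[(6,7-dihydroxy-4-methyl-1-oxo-1,3-dihydro-2-benzofuran-5-yl)oxy]-2,2,7-trimethyl-4H-1,3-benzodioxine-6-carboxylate | O=C1OCc2c(C)c(Oc3c(C(=O)OC)c(C)cc4OC(C)(C)OCc34)c(O)c(O)c12 | intermediate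
17 | methyl 2-[(6,7-dihydroxy-4-methyl-1-oxo-1,3-dihydro-2-benzofuran-5-yl)oxy]-4-hydroxy-3-(hydroxymethyl)-6-methylbenzoate | COC(=O)c1c(C)cc(O)c(CO)c1Oc1c(C)c2c(c(O)c1O)C(=O)OC2 | target

## Step count and risks

Total steps: 8. Longest linear sequence: 8 (1 → 17).

**Step 6 (ring B plus lactone cascade).** The tetrasubstituted diene and the β-substituted ynoate may react slowly, the diene may decompose on heating, or Me3SiOH may be lost instead of MeOSiMe3 to give the 7-methyl ether. The fallback is an anionic annulation that sets out from 7 and 10 and comes back at 14. Compound 10 is silylated separately (Me3SiCl, Et3N, CH2Cl2) and 11 is distilled. Compound 7 is converted with LiN(iPr)2 (THF, −78 °C) into dienolate 8, which adds through its γ-carbon to the β-carbon of 11 (vinylogous Michael addition). The allenyl ester enolate so formed closes onto the enoate ester carbon (Dieckmann-type Claisen condensation) and tautomerises to methyl 5-{5-hydroxy-4-(methoxycarbonyl)-2-methyl-3-[(trimethylsilyloxy)methyl]phenoxy}-2,2,7-trimethyl-4H-1,3-benzodioxine-6-carboxylate F3. K2CO3/MeOH added to the same pot removes the silyl group, and 13 lactonises to 14.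

**Step 7 (ortho-hydroxylation).** The phenol is hydrogen-bonded to the lactone carbonyl and sits ortho to an acceptor, so oxygen transfer may be slow, and quinone 15 is sensitive to nucleophiles. The fallback sets out from 14 and comes back at 16. Magnesium-mediated ortho-formylation (MgCl2, Et3N, paraformaldehyde, MeCN, reflux) gives methyl 5-[(6-formyl-7-hydroxy-4-methyl-1-oxo-1,3-dihydro-2-benzofuran-5-yl)oxy]-2,2,7-trimethyl-4H-1,3-benzodioxine-6-carboxylate F4. Dakin oxidation (urea–hydrogen peroxide, cat. (PhSe)2, CH2Cl2, rt) gives the aryl formate methyl 5-{[6-(formyloxy)-7-hydroxy-4-methyl-1-oxo-1,3-dihydro-2-benzofuran-5-yl]oxy}-2,2,7-trimethyl-4H-1,3-benzodioxine-6-carboxylate F5. Aqueous NaHCO3 in MeOH cleaves the formate to 16.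

**Step 4 (oxa-Michael addition).** The phenol is chelated and flanked on both sides, and addition to an internal alkyl ynoate may stall. The fallback sets out from 5 and 6 and comes back at 9. Hydroiodination of 6 (NaI, AcOH, 70 °C) gives methyl (Z)-3-iodopent-2-enoate F1. Ullmann-type vinyl C–O coupling of 5 with F1 (copper iodide CuI 10 mol %, N,N-dimethylglycine, Cs2CO3, dioxane, 80 °C) proceeds with retention to the Z isomer of 7, methyl 5-{[(2Z)-1-methoxy-1-oxopent-2-en-3-yl]oxy}-2,2,7-trimethyl-4H-1,3-benzodioxine-6-carboxylate F2. Under the conditions of step 5, F2 gives the same dienolate 8 and diene 9.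

## Further compounds

F1 | step 4 | methyl (Z)-3-iodopent-2-enoate | CC/C(I)=C/C(=O)OC
F2 | step 4 | methyl 5-{[(2Z)-1-methoxy-1-oxopent-2-en-3-yl]oxy}-2,2,7-trimethyl-4H-1,3-benzodioxine-6-carboxylate | COC(=O)c1c(C)cc2OC(C)(C)OCc2c1O/C(CC)=C\C(=O)OC
F3 | step 6 | methyl 5-{5-hydroxy-4-(methoxycarbonyl)-2-methyl-3-[(trimethylsilyloxy)methyl]phenoxy}-2,2,7-trimethyl-4H-1,3-benzodioxine-6-carboxylate | COC(=O)c1c(O)cc(Oc2c(C(=O)OC)c(C)cc3OC(C)(C)OCc23)c(C)c1CO[Si](C)(C)C
F4 | step 7 | methyl 5-[(6-formyl-7-hydroxy-4-methyl-1-oxo-1,3-dihydro-2-benzofuran-5-yl)oxy]-2,2,7-trimethyl-4H-1,3-benzodioxine-6-carboxylate | O=C1OCc2c(C)c(Oc3c(C(=O)OC)c(C)cc4OC(C)(C)OCc34)c(C=O)c(O)c12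
F5 | step 7 | methyl 5-{[6-(formyloxy)-7-hydroxy-4-methyl-1-oxo-1,3-dihydro-2-benzofuran-5-yl]oxy}-2,2,7-trimethyl-4H-1,3-benzodioxine-6-carboxylate | O=C1OCc2c(C)c(Oc3c(C(=O)OC)c(C)cc4OC(C)(C)OCc34)c(OC=O)c(O)c12
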